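## Retrosynthetic overview

1. Target 29 ⇒ C8–O ester disconnection: hydroxy lactone aldehyde 23 + acetonide acid 27 (from (R)-solketal 24).
2. Key step, γ-lactone ring (O6–C12): hydroxyl-relayed C(sp3)–H oxidation/lactonisation of the C12 methyl of cyclohexanol 18 (new method); the C15 aldehyde comes from a pre-installed C15 silyl ether.
3. Cyclohexane ring (C6–C7): type 1 carbonyl-ene closure of acyclic aldehyde 17, fixing C6 and C7.
4. C5–C10 bond: reagent-controlled Ireland–Claisen rearrangement of allyl ester 13 (C5 and quaternary C10).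
5. 13 ⇒ allylic alcohol 6 (prenal 1 + allenylboronate 2, then carboalumination) + acid 10. Ring order: carbocycle first, lactone second.

Locants follow elemane numbering: C10 quaternary, C5 bears the C3/C4/C15 propenal unit, C6 lactone carbinol, C7 bears C11(=C13)–C12, C8 ester carbinol. TBS = tert-butyldimethylsilyl.

Assumption: the absolute sense of the two reagent-controlled steps (1 and 7) is assigned by analogy with the closest known cases, and the mirror-image catalyst or controller is used if a test run shows the opposite sense.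

## Route

Step 1
Reactants: 1 3-methylbut-2-enal (prenal); 2 allenylboronic acid pinacol ester
Product: 3 (S)-2-methylhept-2-en-6-yn-4-ol
Conditions: (S)-3,3'-bis(2,4,6-triisopropylphenyl)-1,1'-binaphthyl-2,2'-diyl hydrogen phosphate (5 mol%), 4 Å MS, toluene, −20 °C; aq. NaHCO3
Reagents that add atoms: none
Why: Chiral phosphoric acid-catalysed asymmetric propargylation (SE2' addition of the allenylboronate through a closed six-membered transition state) delivers the propargyl group to the Si face of the enal carbonyl, which sets the C8 carbinol centre as S.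

Step 2
Reactants: 3
Product: 4 (S)-tert-butyldimethyl[(2-methylhept-2-en-6-yn-4-yl)oxy]silane
Conditions: TBSCl, imidazole, DMF, 0 °C → rt
Reagents that add atoms: tert-butyldimethylsilyl chloride CC(C)(C)[Si](C)(C)Cl
Why: Standard silyl ether protection gives a C8–O group that survives the organoaluminium, enolate, hydride and Lewis acid steps, and no stereocentre is touched.

Step 3
Reactants: 4
Product: 6 (S,E)-5-(TBSO)-3,7-dimethylocta-2,6-dien-1-ol, via alkenylalane 5 (not isolated)
Conditions: AlMe3 (3 equiv), Cp2ZrCl2 (0.3 equiv), CH2Cl2, 0 °C → rt; then (CH2O)n, THF, 0 °C → rt; aq. potassium sodium tartrate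
Reagents that add atoms: trimethylaluminium C[Al](C)C; formaldehyde (from paraformaldehyde) C=O
Why: Zirconium-catalysed Negishi carboalumination adds methyl and aluminium syn across the terminal alkyne (methyl to the internal carbon) and the alkenylalane is hydroxymethylated with retention, so only the E-trisubstituted allylic alcohol forms.

Step 4
Reactants: 7 1-(TBSO)propan-2-one; 8 triethyl phosphonoacetate
Product: 9 ethyl (E)-4-(TBSO)-3-methylbut-2-enoate
Conditions: NaH, THF, 0 °C → rt; chromatography (E isomer kept)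
Reagents that add atoms: none
Why: Horner–Wadsworth–Emmons olefination of the α-silyloxy ketone gives mainly the E-enoate (about 4:1), which is separated so that the methyl group sits cis to the carbonyl for the later γ-deprotonation.

Step 5
Reactants: 9
Product: 10 (E)-4-(TBSO)-3-methylbut-2-enoic acid
Conditions: LiOH, THF–MeOH–H2O, 0 °C → rt; aq. NaHSO4 to pH 4
Reagents that add atoms: lithium hydroxide [Li+].[OH-]
Why: Saponification of the ethyl ester leaves the primary silyl ether and the alkene geometry unchanged.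

Step 6
Reactants: 10; 6
Product: 13 (2E,5S)-5-(TBSO)-3,7-dimethylocta-2,6-dien-1-yl 3-[(TBSO)methyl]but-3-enoate, via acid chloride 11 (not isolated), via vinylketene 12 (not isolated)
Conditions: 1-chloro-N,N,2-trimethylprop-1-en-1-amine, CH2Cl2, 0 °C; then 6, Et3N, CH2Cl2, −78 → 0 °C
Reagents that add atoms: none
Why: Acylation through a vinylketene: Et3N removes HCl from the acid chloride by 1,4-elimination at the cis γ-methyl group and the alcohol adds to the ketene with kinetic α-protonation, so the ester C–O bond forms directly as the β,γ-unsaturated isomer, as known for 3-methylbut-2-enoyl chloride.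

Step 7
Reactants: 13
Product: 15 (2R,3S,5S)-5-(TBSO)-2-[3-(TBSO)prop-1-en-2-yl]-3-ethenyl-3,7-dimethyloct-6-enoic acid, via boron ketene acetal 14 (not isolated)
Conditions: (4R,5R)-2-bromo-1,3-bis{[3,5-bis(trifluoromethyl)phenyl]sulfonyl}-4,5-diphenyl-1,3,2-diazaborolidine (1.3 equiv, made in the flask from the (R,R)-bis-sulfonamide and BBr3, volatiles removed), Et3N, toluene–hexane, −78 °C; then −20 → 4 °C, 5–10 d; aqueous work-up
Reagents that add atoms: none
Why: Soft enolisation of the β,γ-unsaturated ester gives the E(O)-boron ketene acetal, and its enantioselective Ireland–Claisen rearrangement through a chair transition state (E-allyl unit, α-substituent cis to the allyl oxygen) sets C5 (R) and the quaternary C10 (S) under reagent control, independent of the remote C8 centre.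

Step 8
Reactants: 15
Product: 16 (2R,3S,5S)-5-(TBSO)-2-[3-(TBSO)prop-1-en-2-yl]-3-ethenyl-3,7-dimethyloct-6-en-1-ol
Conditions: LiAlH4, THF, 0 °C → rt
Reagents that add atoms: none
Why: Hydride reduction of the hindered carboxylic acid to the primary alcohol leaves the silyl ethers and the isolated alkenes untouched.

Step 9
Reactants: 16
Product: 17 (2R,3S,5S)-5-(TBSO)-2-[3-(TBSO)prop-1-en-2-yl]-3-ethenyl-3,7-dimethyloct-6-enal
Conditions: Dess–Martin periodinane, NaHCO3, CH2Cl2, 0 °C → rt
Reagents that add atoms: none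
Why: Buffered Dess–Martin oxidation gives the α-branched aldehyde without epimerising C5 or moving the β,γ-double bond into conjugation.

Step 10
Reactants: 17
Product: 18 8α,15-bis(TBSO)elema-1,3,11(13)-trien-6α-ol (5α-H, 7α-H, 10β-methyl)
Conditions: Me2AlCl (1.5 equiv), CH2Cl2, −78 → −30 °C; aq. potassium sodium tartrate
Reagents that add atoms: none
Why: Type 1 intramolecular carbonyl-ene reaction (as in citronellal to isopulegol) through a chair transition state with the C5 side chain, the C8 silyl ether and the C10 vinyl group equatorial transfers a hydrogen from the E-methyl group and sets C6 (α-OH) and C7 (β-isopropenyl) trans-diequatorial.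

Step 11
Reactants: 18
Product: 21 8α,15-bis(TBSO)elema-1,3,11(13)-trien-12,6α-olide, via allylic diol 19 (not isolated), via lactol 20 (not isolated)
Conditions: SeO2 (0.3 equiv), 2,2,6,6-tetramethylpiperidin-1-oxyl (TEMPO, 0.15 equiv), PhI(OAc)2 (3.3 equiv), H2O (2 equiv), CH2Cl2, 25 °C
Reagents that add atoms: selenium dioxide O=[Se]=O; water O
Why: Proposed new method: a selenium/oxoammonium relay C–H lactonisation in which tetravalent selenium hydroxylates C12 by the usual ene/[2,3]-sigmatropic sequence (C12 is the only allylic methyl on an alkene not deactivated by an allylic oxygen), trivalent iodine reoxidises the divalent selenium by-product so SeO2 is catalytic, and the TEMPO-derived oxoammonium ion, turned over by the same PhI(OAc)2, oxidises the new primary allylic alcohol to the enal, which the adjacent 6-OH traps as the lactol that is oxidised again to the trans-fused α-methylene lactone, the hindered secondary 6-OH itself being too slow for TEMPO; the closest known reactions are catalytic SeO2/tert-butyl hydroperoxide allylic hydroxylation and TEMPO/PhI(OAc)2 oxidative lactonisation of 1,4-diols.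

Step 12
Reactants: 21
Product: 22 8α,15-dihydroxyelema-1,3,11(13)-trien-12,6α-olide
Conditions: HF·pyridine, pyridine, THF, 0 °C → rt
Reagents that add atoms: none
Why: Buffered acidic fluoride desilylation removes both TBS ethers without the base-induced translactonisation to the 8,12-olide that a free 8-alkoxide would cause.

Step 13
Reactants: 22
Product: 23 8α-hydroxy-15-oxoelema-1,3,11(13)-trien-12,6α-olide
Conditions: MnO2 (20 equiv), CH2Cl2, rt
Reagents that add atoms: none
Why: Manganese dioxide oxidises only the primary allylic C15 alcohol to the 2-substituted propenal and leaves the saturated secondary 8-OH and the lactone untouched.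

Step 14
Reactants: 24 (R)-solketal [(R)-(2,2-dimethyl-1,3-dioxolan-4-yl)methanol]
Product: 26 (R)-4-ethynyl-2,2-dimethyl-1,3-dioxolane, via aldehyde 25 (not isolated)
Conditions: 2,2,6,6-tetramethylpiperidin-1-oxyl (TEMPO, 10 mol%), PhI(OAc)2, CH2Cl2, rt; then MeOH, K2CO3, dimethyl (1-diazo-2-oxopropyl)phosphonate, 0 °C → rt
Reagents that add atoms: dimethyl (1-diazo-2-oxopropyl)phosphonate CC(=O)C(=[N+]=[N-])P(=O)(OC)OC
Why: Nitroxyl oxidation followed in the same flask by Seyferth–Gilbert homologation (Ohira–Bestmann reagent) converts the configurationally labile (S)-glyceraldehyde acetonide straight into the alkyne, so the chiral-pool centre is carried over without racemisation.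

Step 15
Reactants: 26
Product: 27 (R)-2-(2,2-dimethyl-1,3-dioxolan-4-yl)prop-2-enoic acid
Conditions: Pd(OAc)2 (1 mol%), diphenyl(2-pyridyl)phosphine (8 mol%), methanesulfonic acid (4 mol%), CO (20 bar), H2O (3 equiv), acetone, 50 °C
Reagents that add atoms: carbon monoxide [C-]#[O+]; water O
Why: Palladium-catalysed Markovnikov hydroxycarbonylation of the terminal alkyne (pyridylphosphine as proton relay, CO insertion, hydrolysis of the acyl–palladium bond) gives the 2-substituted acrylic acid, with the stereocentre untouched and acetone as solvent keeping the acetonide in place.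

Step 16
Reactants: 23; 27
Product: 28 8α-{[(R)-2-(2,2-dimethyl-1,3-dioxolan-4-yl)prop-2-enoyl]oxy}-15-oxoelema-1,3,11(13)-trien-12,6α-olide
Conditions: 2-methyl-6-nitrobenzoic anhydride (1.3 equiv), 4-(dimethylamino)pyridine (0.3 equiv), Et3N, CH2Cl2, rt
Reagents that add atoms: none
Why: Shiina mixed-anhydride esterification forms the C8–O ester bond on the equatorial secondary alcohol under mild conditions with retention at C8 and at the side-chain centre.

Step 17
Reactants: 28
Product: 29 CNP0204284.1 [8α-{[(3R)-3,4-dihydroxy-2-methylidenebutanoyl]oxy}-15-oxoelema-1,3,11(13)-trien-12,6α-olide]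
Conditions: AcOH–H2O (4:1), 40 °C
Reagents that add atoms: none
Why: Mild acid-catalysed acetal hydrolysis frees the side-chain diol without affecting the enal, the two acrylate-type esters or any stereocentre.

## Compound list

1 | 3-methylbut-2-enal (prenal) | CC(C)=CC=O | starting material
2 | allenylboronic acid pinacol ester | C=C=CB1OC(C)(C)C(C)(C)O1 | starting material
3 | (S)-2-methylhept-2-en-6-yn-4-ol | C#CC[C@H](O)C=C(C)C | intermediate
4 | (S)-tert-butyldimethyl[(2-methylhept-2-en-6-yn-4-yl)oxy]silane | C#CC[C@H](O[Si](C)(C)C(C)(C)C)C=C(C)C | intermediate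
5 | dimethyl[(1E,4S)-4-(TBSO)-2,6-dimethylhepta-1,5-dien-1-yl]alane | C[Al](C)/C=C(\C)C[C@H](O[Si](C)(C)C(C)(C)C)C=C(C)C | intermediate
6 | (S,E)-5-(TBSO)-3,7-dimethylocta-2,6-dien-1-ol | OC/C=C(\C)C[C@H](O[Si](C)(C)C(C)(C)C)C=C(C)C | intermediate
7 | 1-(TBSO)propan-2-one | CC(=O)CO[Si](C)(C)C(C)(C)C | starting material
8 | triethyl phosphonoacetate | CCOC(=O)CP(=O)(OCC)OCC | starting material
9 | ethyl (E)-4-(TBSO)-3-methylbut-2-enoate | CCOC(=O)/C=C(\C)CO[Si](C)(C)C(C)(C)C | intermediate
10 | (E)-4-(TBSO)-3-methylbut-2-enoic acid | OC(=O)/C=C(\C)CO[Si](C)(C)C(C)(C)C | intermediate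
11 | (E)-4-(TBSO)-3-methylbut-2-enoyl chloride | ClC(=O)/C=C(\C)CO[Si](C)(C)C(C)(C)C | intermediate
12 | 3-[(TBSO)methyl]buta-1,3-dien-1-one (vinylketene) | O=C=CC(=C)CO[Si](C)(C)C(C)(C)C | intermediate
13 | (2E,5S)-5-(TBSO)-3,7-dimethylocta-2,6-dien-1-yl 3-[(TBSO)methyl]but-3-enoate | C=C(CC(=O)OC/C=C(\C)C[C@H](O[Si](C)(C)C(C)(C)C)C=C(C)C)CO[Si](C)(C)C(C)(C)C | intermediate
14 | E(O)-boron ketene acetal of 13 with the (4R,5R)-diazaborolidine (O–B trans to the propenyl substituent) | C=C(CO[Si](C)(C)C(C)(C)C)/C=C(\OC/C=C(\C)C[C@H](O[Si](C)(C)C(C)(C)C)C=C(C)C)OB1N(S(=O)(=O)c2cc(cc(c2)C(F)(F)F)C(F)(F)F)[C@H](c2ccccc2)[C@@H](c2ccccc2)N1S(=O)(=O)c1cc(cc(c1)C(F)(F)F)C(F)(F)F | intermediate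
15 | (2R,3S,5S)-5-(TBSO)-2-[3-(TBSO)prop-1-en-2-yl]-3-ethenyl-3,7-dimethyloct-6-enoic acid | C=C[C@](C)(C[C@H](O[Si](C)(C)C(C)(C)C)C=C(C)C)[C@@H](C(=O)O)C(=C)CO[Si](C)(C)C(C)(C)C | intermediate
16 | (2R,3S,5S)-5-(TBSO)-2-[3-(TBSO)prop-1-en-2-yl]-3-ethenyl-3,7-dimethyloct-6-en-1-ol | C=C[C@](C)(C[C@H](O[Si](C)(C)C(C)(C)C)C=C(C)C)[C@@H](CO)C(=C)CO[Si](C)(C)C(C)(C)C | intermediate
17 | (2R,3S,5S)-5-(TBSO)-2-[3-(TBSO)prop-1-en-2-yl]-3-ethenyl-3,7-dimethyloct-6-enal | C=C[C@](C)(C[C@H](O[Si](C)(C)C(C)(C)C)C=C(C)C)[C@@H](C=O)C(=C)CO[Si](C)(C)C(C)(C)C | intermediate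
18 | 8α,15-bis(TBSO)elema-1,3,11(13)-trien-6α-ol | C=C[C@]1(C)C[C@H](O[Si](C)(C)C(C)(C)C)[C@@H](C(C)=C)[C@H](O)[C@H]1C(=C)CO[Si](C)(C)C(C)(C)C | intermediate
19 | 8α,15-bis(TBSO)elema-1,3,11(13)-triene-6α,12-diol | C=C[C@]1(C)C[C@H](O[Si](C)(C)C(C)(C)C)[C@@H](C(=C)CO)[C@H](O)[C@H]1C(=C)CO[Si](C)(C)C(C)(C)C | intermediate
20 | 8α,15-bis(TBSO)-6α,12-epoxyelema-1,3,11(13)-trien-12-ol (lactol, anomer mixture) | C=C[C@]1(C)C[C@H](O[Si](C)(C)C(C)(C)C)[C@H]2C(=C)C(O)O[C@@H]2[C@H]1C(=C)CO[Si](C)(C)C(C)(C)C | intermediate
21 | 8α,15-bis(TBSO)elema-1,3,11(13)-trien-12,6α-olide | C=C[C@]1(C)C[C@H](O[Si](C)(C)C(C)(C)C)[C@H]2C(=C)C(=O)O[C@@H]2[C@H]1C(=C)CO[Si](C)(C)C(C)(C)C | intermediate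
22 | 8α,15-dihydroxyelema-1,3,11(13)-trien-12,6α-olide | C=C[C@]1(C)C[C@H](O)[C@H]2C(=C)C(=O)O[C@@H]2[C@H]1C(=C)CO | intermediate
23 | 8α-hydroxy-15-oxoelema-1,3,11(13)-trien-12,6α-olide | C=C[C@]1(C)C[C@H](O)[C@H]2C(=C)C(=O)O[C@@H]2[C@H]1C(=C)C=O | intermediate
24 | (R)-solketal | OC[C@@H]1COC(C)(C)O1 | starting material
25 | (S)-2,2-dimethyl-1,3-dioxolane-4-carbaldehyde | O=C[C@@H]1COC(C)(C)O1 | intermediate
26 | (R)-4-ethynyl-2,2-dimethyl-1,3-dioxolane | C#C[C@@H]1COC(C)(C)O1 | intermediate
27 | (R)-2-(2,2-dimethyl-1,3-dioxolan-4-yl)prop-2-enoic acid | C=C(C(=O)O)[C@@H]1COC(C)(C)O1 | intermediate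
28 | 8α-{[(R)-2-(2,2-dimethyl-1,3-dioxolan-4-yl)prop-2-enoyl]oxy}-15-oxoelema-1,3,11(13)-trien-12,6α-olide | C=C[C@]1(C)C[C@H](OC(=O)C(=C)[C@@H]3COC(C)(C)O3)[C@H]2C(=C)C(=O)O[C@@H]2[C@H]1C(=C)C=O | intermediate
29 | CNP0204284.1 | C=C[C@]1(C)C[C@H](OC(=O)C(=C)[C@@H](O)CO)[C@H]2C(=C)C(=O)O[C@@H]2[C@H]1C(=C)C=O | target

## Step count and risks

Total: 17 steps. Longest linear sequence: 13 steps (1, 2, 3, 6, 7, 8, 9, 10, 11, 12, 13, 16, 17). Steps 4–5 and 14–15 are side branches.

The three steps most likely to fail: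

**Step 7 (Ireland–Claisen).** The rearrangement builds a quaternary centre and is slow. The E(O) geometry of an α-alkenyl ester enolate is less secure than for simple esters, and the Lewis-acidic boron reagent may attack the allylic silyl ethers. The fallback sets out from 13 and gives up reagent control. LDA in THF at −78 °C followed by TMSCl/Et3N gives the E(O) trimethylsilyl ketene acetal F1, which rearranges on warming through the same chair to the trimethylsilyl esters F2. Aqueous work-up gives 15 together with its (2S,3R,5S)-diastereomer F3 in about 1:1 ratio (same C5/C10 relative configuration, opposite sense relative to C8). The two are separated by chromatography, or after step 10 where only material from 15 can give the all-equatorial 18. The fallback comes back at 15.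

**Step 10 (carbonyl-ene closure).** In the desired chair the equatorial C8 silyl ether suffers allylic 1,3-strain with the Z-methyl of the ene alkene. This may lower the C6/C7 selectivity, and the Lewis acid may ionise the allylic silyl ether.

**Step 11 (proposed relay lactonisation).** Turnover of selenium by trivalent iodine is unproven, and the oxoammonium ion could attack the electron-rich alkenes or, slowly, the 6-OH. The fallback uses known chemistry and sets out from 18. SeO2 (0.5 equiv) with tert-butyl hydroperoxide in CH2Cl2 gives the allylic diol 19 (with some lactol 20), which is isolated. A separate TEMPO/PhI(OAc)2 (or MnO2) oxidative lactonisation then gives the lactone. The fallback comes back at 21 and makes no compound outside the list (F0).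

Further compounds

F1 | step 7 | E(O) trimethylsilyl ketene acetal of 13 | C=C(CO[Si](C)(C)C(C)(C)C)/C=C(\OC/C=C(\C)C[C@H](O[Si](C)(C)C(C)(C)C)C=C(C)C)O[Si](C)(C)C
F2 | step 7 | trimethylsilyl esters of 15 and of F3 (mixture at C2 and C3) | C=CC(C)(C[C@H](O[Si](C)(C)C(C)(C)C)C=C(C)C)C(C(=O)O[Si](C)(C)C)C(=C)CO[Si](C)(C)C(C)(C)C
F3 | step 7 | (2S,3R,5S)-5-(TBSO)-2-[3-(TBSO)prop-1-en-2-yl]-3-ethenyl-3,7-dimethyloct-6-enoic acid | C=C[C@@](C)(C[C@H](O[Si](C)(C)C(C)(C)C)C=C(C)C)[C@H](C(=O)O)C(=C)CO[Si](C)(C)C(C)(C)C
F0 | step 11 | none | none
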